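The spiro-dihydropyran is cut 3 + 3: the O–C8–C13 unit of the terpene, a β-hydroxyalkyl radical with the oxygen already on the spiro carbon C8, against the C1′–C2′–C3′ unit of an alkylidene syncarpic acid, a Michael acceptor beside a ketone. One operation, a Giese addition followed by dehydrative ring closure, unites two C15 halves: it forms C13–C1′, sets C1′ and closes the vinylogous ester bond O–C3′. Its precursors are the iodohydrin made from kobusone (caryophyllene oxide without C13) and the Knoevenagel enone of syncarpic acid and isovaleraldehyde. The 4,5-epoxide is carried through and converted into the (3Z,5S)-allylic alcohol at the end.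

Key step: step 6

Remark: caryophyllane numbering is used for the terpene half (C4/C5 epoxide or carbinol region, C8 spiro carbon, C13 its CH2); C1′ is the CH that bears isobutyl, C2′ and C3′ are the α-carbon and the enol-ether carbon of the syncarpic ring.

Step 1
Reactants: 1 (−)-caryophyllene oxide
Product: 2 kobusone
Conditions: O3, CH2Cl2, −78 °C; then Me2S, −78 °C → rt
Reagents that add atoms: ozone, [O-][O+]=O
Why: Ozonolysis with reductive work-up cleaves the only C=C (C8=C13) to the C8 ketone and leaves the trisubstituted epoxide and the four stereocentres untouched.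

Step 2
Reactants: 2 kobusone
Product: 3 iodohydrin (8-hydroxy-13-iodo-4,5-epoxide)
Conditions: CH2I2, SmI2, THF, 0 °C → rt; sat. aq. NH4Cl
Reagents that add atoms: diiodomethane, ICI
Why: Barbier-type iodomethylation of the ketone by the iodomethylsamarium carbenoid, which should attack the outer face of the C8 carbonyl (away from H1 and the transannular C4–C5 bridge), so that CH2I ends outside and the hydroxyl inside, the C8 configuration of the target.

Step 3
Reactants: 4 2′,4′,6′-trihydroxyacetophenone
Product: 5 acetylsyncarpic acid
Conditions: NaOMe (excess), MeI (excess), MeOH, 0 °C → reflux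
Reagents that add atoms: iodomethane, CI
Why: Exhaustive dearomative C-methylation of the acylphloroglucinol enolate puts two methyl groups on each free ring carbon and locks the ring as the β-triketone.

Step 4
Reactants: 5 acetylsyncarpic acid
Product: 6 syncarpic acid
Conditions: 6 M aq. HCl, reflux
Reagents that add atoms: none
Why: Acid-promoted retro-Claisen deacylation of the 2-acyl-1,3-dione removes the acetyl group.

Step 5
Reactants: 6 syncarpic acid; 7 isovaleraldehyde
Product: 8 alkylidene trione
Conditions: pyrrolidine (10 mol %), AcOH (10 mol %), MgSO4, CH2Cl2, 0 °C → rt; used at once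
Reagents that add atoms: none
Why: Knoevenagel condensation of the cyclic 1,3-dione with the aldehyde; the two flanking carbonyls are equivalent, so there is no E/Z issue, and immediate use avoids tautomerisation to the dienol.

Step 6
Reactants: 3 iodohydrin; 8 alkylidene trione (3 equiv)
Product: 10 spiro-dihydropyran epoxide (1R,4R,5R,8S,9S,1′S), via Giese adduct 9 (not isolated)
Conditions: Bu3SnH (slow addition), Et3B (0.2 equiv)/air, toluene, −20 °C → rt; then PPTS (10 mol %), 4 Å MS, 50 °C
Reagents that add atoms: none
Why: Bu3Sn• takes iodine from 3, the primary β-hydroxyalkyl radical at C13 adds to the alkylidene carbon C1′ of 8 (Giese reaction), and the radical between the two carbonyls takes hydrogen from Bu3SnH to give the enolised 2-alkyl trione 9. The closest known types are the Giese addition of alkyl iodides to alkylidene 1,3-dicarbonyls and the acid-catalysed cyclodehydration of δ-hydroxy 1,3-diones to fused dihydropyranones, which together amount to a formal [3+3] annulation. The dihydropyran closes by 6-exo-trig attack of the C8 hydroxyl on the neighbouring ring carbonyl C3′ followed by loss of water, and because the two carbonyls that flank C2′ are equivalent only one constitution can form. C1′ is the only new stereocentre and is controlled by C8: in a folded, hydrogen-bonded transition state (C8–OH to the carbonyl syn to H1′, C8 anti to the isobutyl group, forming bond anti to the C9 methine) the radical should reach the face that places isobutyl cis to C9 across the pyran, as in the target, though this bias rests on a non-covalent contact and may be modest. The step needs addition to 8 to outrun reduction of the radical (excess 8, slow hydride addition), retention at C8 (closure through the carbonyl under weak acid never breaks the C8–O bond) and survival of the 4,5-epoxide (no strong Lewis or Brønsted acid).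

Step 7
Reactants: 10 spiro-dihydropyran epoxide
Product: 11 (3Z,5R)-allylic alcohol
Conditions: Et2Al(TMP) (from LiTMP and Et2AlCl, 4 equiv), toluene, 0 °C → rt; aq. Rochelle salt
Reagents that add atoms: none
Why: Base-promoted syn-β-elimination of the epoxide (epoxide-to-allylic-alcohol isomerisation) in which the aluminium amide binds the oxygen on the side of H5 and removes a C3 hydrogen (cis to H5) and not a methyl hydrogen, the nine-membered ring should favour the cis (Z) olefin, and the C5–O bond is untouched (5R).

Step 8
Reactants: 11 (3Z,5R)-allylic alcohol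
Product: 12 (5S)-4-nitrobenzoate
Conditions: 4-nitrobenzoic acid, PPh3, DIAD, THF, 0 °C → rt
Reagents that add atoms: 4-nitrobenzoic acid, O=C(O)c1ccc(cc1)[N+](=O)[O-]
Why: Mitsunobu reaction, in which SN2 displacement of the activated C5 oxygen by the carboxylate inverts C5 from R to S.

Step 9
Reactants: 12 (5S)-4-nitrobenzoate
Product: 13 Tomentodione P
Conditions: K2CO3, MeOH, 0 °C → rt
Reagents that add atoms: none
Why: Transesterification (methanolysis) of the activated aryl ester frees the 5S alcohol, while the trione-derived ring has no enolisable position and the hindered vinylogous ester should not be attacked.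

Compound list
1 | (−)-caryophyllene oxide, (1R,4R,5R,9S)-4,5-epoxycaryophyll-8(13)-ene | C[C@@]12CC[C@@H]3[C@H](CC3(C)C)C(=C)CC[C@H]1O2 | starting material
2 | kobusone, (1R,4R,5R,9S)-4,5-epoxy-13-norcaryophyllan-8-one | C[C@@]12CC[C@@H]3[C@H](CC3(C)C)C(=O)CC[C@H]1O2 | intermediate
3 | (1R,4R,5R,8R,9S)-4,5-epoxy-13-iodocaryophyllan-8-ol (tertiary C8–OH, C13 = CH2I) | C[C@@]12CC[C@@H]3[C@H](CC3(C)C)[C@@](O)(CI)CC[C@H]1O2 | intermediate
4 | 2′,4′,6′-trihydroxyacetophenone | CC(=O)c1c(O)cc(O)cc1O | starting material
5 | acetylsyncarpic acid, 2-acetyl-4,4,6,6-tetramethylcyclohexane-1,3,5-trione (enol form) | CC(=O)C1=C(O)C(C)(C)C(=O)C(C)(C)C1=O | intermediate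
6 | syncarpic acid, 2,2,4,4-tetramethylcyclohexane-1,3,5-trione | O=C1CC(=O)C(C)(C)C(=O)C1(C)C | intermediate
7 | isovaleraldehyde (3-methylbutanal) | CC(C)CC=O | starting material
8 | 2-(3-methylbutylidene)-4,4,6,6-tetramethylcyclohexane-1,3,5-trione | CC(C)CC=C1C(=O)C(C)(C)C(=O)C(C)(C)C1=O | intermediate
9 | Giese adduct (not isolated): (8S)-4,5-epoxy-8-hydroxycaryophyllan-13-yl bonded through C13 to C1′ (S) of 2-(3-methylbutyl)syncarpic acid, enol form | C[C@@]12CC[C@@H]3[C@H](CC3(C)C)[C@](O)(CC[C@H]1O2)C[C@H](CC(C)C)C1=C(O)C(C)(C)C(=O)C(C)(C)C1=O | intermediate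
10 | spiro-dihydropyran epoxide (1R,4R,5R,8S,9S,1′S): target skeleton with the 4R,5R-epoxide in place of the C3=C4/C5–OH unit | C[C@@]12CC[C@@H]3[C@H](CC3(C)C)[C@]4(CC[C@H]1O2)C[C@H](CC(C)C)C1=C(O4)C(C)(C)C(=O)C(C)(C)C1=O | intermediate
11 | (1R,3Z,5R,8S,9S,1′S)-allylic alcohol, the C5 epimer of the target | C/C1=C/C[C@@H]2[C@H](CC2(C)C)[C@]2(CC[C@H]1O)C[C@H](CC(C)C)C1=C(O2)C(C)(C)C(=O)C(C)(C)C1=O | intermediate
12 | (1R,3Z,5S,8S,9S,1′S)-5-O-(4-nitrobenzoyl) derivative of the target | C/C1=C/C[C@@H]2[C@H](CC2(C)C)[C@]2(CC[C@@H]1OC(=O)c1ccc(cc1)[N+](=O)[O-])C[C@H](CC(C)C)C1=C(O2)C(C)(C)C(=O)C(C)(C)C1=O | intermediate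
13 | Tomentodione P, (1R,3Z,5S,8S,9S,1′S) | C/C1=C/C[C@@H]2[C@H](CC2(C)C)[C@]2(CC[C@@H]1O)C[C@H](CC(C)C)C1=C(O2)C(C)(C)C(=O)C(C)(C)C1=O | target

Total step count: 9.
Longest linear sequence: 7 steps (4 → 5 → 6 → 8 → 10 → 11 → 12 → 13); 6 steps from 1.

Steps most likely to fail

Step 6. Three processes may spoil it. The C13 radical may be reduced before it adds, or the acceptor may tautomerise or dimerise. The radical may add through an open transition state with poor facial selectivity at C1′. The epoxide may open under acid during ring closure. The fallback forms the pyran by cycloaddition and not by radical addition. It sets out from 1: isomerisation with Et2Al(TMP) should give (3Z,5R)-caryophylla-3,8(13)-dien-5-ol F1, Mitsunobu inversion with 4-nitrobenzoic acid its (5S)-4-nitrobenzoate F2, and methanolysis (K2CO3, MeOH) (3Z,5S)-caryophylla-3,8(13)-dien-5-ol F3. The inverse-electron-demand oxa-Diels–Alder reaction of F3 with 8 (toluene, 80 °C) then closes the spiro-pyran on the exocyclic olefin. The isomers at C8 and C1′ are separated by chromatography and the route is rejoined at 13.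

Step 7. The base may remove a methyl hydrogen (exocyclic olefin), the trans ring olefin may form, or the aluminium amide may engage the carbonyl groups. The fallback sets out from 10 and does not rely on kinetic control of the elimination. Reductive epoxide opening and β-hydride elimination with Cp2TiCl (from Cp2TiCl2 and Zn, THF) should give the exocyclic (5R)-4(12)-en-5-ol F4, and DMP oxidation the exo-methylene enone F5. RhCl3·3H2O in EtOH at 80 °C should move the double bond into the ring to the conjugated, thermodynamically preferred (3Z)-enone F6. Corey–Bakshi–Shibata reduction ((R)-Me-CBS, catecholborane, toluene, −78 °C) should set 5S under reagent control. The route is rejoined at 13, so steps 8 and 9 are not needed.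

Step 2. The carbenoid may add to the other face of the ketone (wrong C8 configuration), or the iodohydrin may be reduced further. The fallback sets out from 1 and delivers oxygen, not carbon, to the accessible face, which inverts the outcome at C8. Epoxidation of C8=C13 with mCPBA (CH2Cl2, NaHCO3, 0 °C) should give the 4,5:8,13-diepoxide F7. PhSeNa (from PhSeSePh and NaBH4, EtOH) should open the spiro-epoxide at its unhindered CH2 to the β-hydroxy selenide F8. F8 takes the place of 3 in step 6 (Bu3Sn• abstracts the phenylselanyl group), and the route is rejoined at 10.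

Further compounds
F1 | step 6 | (1R,3Z,5R,9S)-caryophylla-3,8(13)-dien-5-ol | C/C1=C/C[C@@H]2[C@H](CC2(C)C)C(=C)CC[C@H]1O
F2 | step 6 | (1R,3Z,5S,9S)-caryophylla-3,8(13)-dien-5-yl 4-nitrobenzoate | C/C1=C/C[C@@H]2[C@H](CC2(C)C)C(=C)CC[C@@H]1OC(=O)c1ccc(cc1)[N+](=O)[O-]
F3 | step 6 | (1R,3Z,5S,9S)-caryophylla-3,8(13)-dien-5-ol | C/C1=C/C[C@@H]2[C@H](CC2(C)C)C(=C)CC[C@@H]1O
F4 | step 7 | exocyclic allylic alcohol: (5R)-4(12)-en-5-ol isomer of 11 | C=C1CC[C@@H]2[C@H](CC2(C)C)[C@]2(CC[C@H]1O)C[C@H](CC(C)C)C1=C(O2)C(C)(C)C(=O)C(C)(C)C1=O
F5 | step 7 | exo-methylene enone: 4(12)-en-5-one | C=C1CC[C@@H]2[C@H](CC2(C)C)[C@]2(CCC1=O)C[C@H](CC(C)C)C1=C(O2)C(C)(C)C(=O)C(C)(C)C1=O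
F6 | step 7 | (3Z)-3-en-5-one: 5-oxo analogue of the target | C/C1=C/C[C@@H]2[C@H](CC2(C)C)[C@]2(CCC1=O)C[C@H](CC(C)C)C1=C(O2)C(C)(C)C(=O)C(C)(C)C1=O
F7 | step 2 | 4,5:8,13-diepoxycaryophyllane with the C8 configuration of 3 | C[C@@]12CC[C@@H]3[C@H](CC3(C)C)[C@@]4(CO4)CC[C@H]1O2
F8 | step 2 | 4,5-epoxy-13-(phenylselanyl)caryophyllan-8-ol with the C8 configuration of 3 | C[C@@]12CC[C@@H]3[C@H](CC3(C)C)[C@@](O)(C[Se]c4ccccc4)CC[C@H]1O2
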